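(All runs stem from a simulated flask for substances that don't exist, noise included.)

Target climbs along one curve in Thursday's and Friday's runs, so the question is what could hold elm, with its longer time, down near ash.

| setting | Thursday's | Friday's | elm | ash |
|---|---|---|---|---|
| substrate | 0.25 M | 0.25 M | 0.25 M | 0.25 M |
| partner | 0.50 M | 0.50 M | 0.500 M | 0.500 M |
| scavenger | 0.25 M (in portions, 3) | 0.56 M (in portions, 3) | 0.375 M | 0.375 M (in portions, 3) |
| initiator | 12 mM | 12 mM | 12 mM | 12 mM |
| remark | run made earlier; portions every 3.0 min | run made earlier; portions every 3.0 min | everything together at the start | the portions of scavenger follow each other after 3.0 min, the first at the start |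
| time |  |  | 30 min | 10 min |

| run | time / min | target / % |
|---|---|---|
| Thursday's | 1.00 | 6.9 |
| Thursday's | 1.33 | 8.7 |
| Thursday's | 2.00 | 13.1 |
| Thursday's | 3.00 | 18.3 |
| Thursday's | 5.00 | 28.9 |
| Thursday's | 8.00 | 41.2 |
| Thursday's | 12.0 | 53.7 |
| Friday's | 0.667 | 5.0 |
| Friday's | 2.00 | 12.2 |
| Friday's | 3.00 | 19.0 |
| Friday's | 5.00 | 29.0 |
| Friday's | 8.00 | 41.7 |
| Friday's | 10.0 | 48.3 |
| Friday's | 12.0 | 54.3 |

(standard deviation of a reading: 0.5 percentage points)

- which of the two ends with the higher amount of target, in percent of the substrate charged ("neither" if they lie within 2 percentage points) (elm / ash / neither)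
- target at the end, in percent of the substrate charged, elm
- target at the end, in percent of the substrate charged, ash

- the numbers in the tables scatter with a standard deviation of 0.5 percentage points

Take the rate as proportional to substrate and to partner, with partner falling as substrate goes. The fresh-partner constant (a pseudo-first-order constant) is then the fraction of remaining substrate consumed per minute while partner stands at its charge. The mean of the two readings at 12.0 min, 54.0%, gives 0.0770 min⁻¹. This reckoning, which is not the forecast's, puts ash at 48.4% and elm at 81.3%.

Turn the question round. To stay within 2 points of ash, elm must end near 50.4%, so its mean constant must be 0.0274 min⁻¹, a third of the value read. That is a fall of 0.0496 min⁻¹. Scavenger is one suspect, and the two runs allow its correction to be reckoned. Going from Thursday's charge to Friday's shifted the constant by 0.001489 min⁻¹, far less than that fall, and the reading itself lies within the scatter. Friday's flask also held 0.373 M after its second portion, about elm's charge. Elm's opening dose is still larger than Friday's first portion, and no run shows that dose during the first 3.0 min. Initiator's decay is a second possible correction, and this one stays unreckoned here: the runs stop at 12.0 min, short of elm's 30 min.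

The forecast gives elm, with elm at 80% and ash at 48%, and its ground for elm is that “Friday's cumulative 0.56 M caused no harm”.

Elm ends at 82.2% and ash at 48.0%, a difference of 34 points, of which the way scavenger goes in holds 0 points, averaged over the orders of changing. Elm's end, put through the same law, gives a constant of 0.0797 min⁻¹, well above the 0.0274 min⁻¹ that the opposite outcome needed.

    substrate + second chain carrier → released group + first chain carrier (k = 2300 M⁻¹ s⁻¹)
    2 second chain carrier → ended chains (k = 2.90 × 10⁷ M⁻¹ s⁻¹)
    partner + first chain carrier → target + second chain carrier (k = 4300 M⁻¹ s⁻¹)
    partner + released group ⇌ idle adduct, settled at all times (K = 0.670 M⁻¹)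
    initiator → 2 initiating radical (k = 5.70 × 10⁻⁴ s⁻¹)
    substrate + initiating radical → capped initiator + first chain carrier (k = 1.50 × 10⁵ M⁻¹ s⁻¹)
    scavenger + released group → scavenged by-product (k = 0.210 M⁻¹ s⁻¹)

For a neighbour of ash, alike but charged with 0.062 M of substrate, the constant 0.0770 min⁻¹ gives 52.4%. The computed result is 54.3%.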